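Ring A of the target (C1–C5, C10) is the cyclopentanone of the (S)-hydrindenedione plus one carbon: the bought bicycle already holds quaternary C5 with its methyl and the C9=C10–C8=O enone of ring B, so C4 and its methyl are inserted between C3 and C5. In one operation a selenium-stabilised ethyl anion adds to the C3 carbonyl and silver-induced loss of selenium makes C5 migrate from C3 to C4, which turns the five-membered ring into ring A with the C3 ketone and the C4 methyl in place. The precursor is the hydrindenedione with its enone masked as the dienol ethyl ether. Reduction, C7 alkylidenation, C9 hydroxylation and acylation complete the route.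

Key step: step 3

Remark: target numbering is used for every bicyclic compound (C3 ester carbinol, C4 and C5 methyl-bearing, C8 ketone, C9 carbinol, C10 ring-fusion CH, C7=C11, C12 CH2OH, C13 vinyl methyl); β is the face of the C5 methyl; the silyloxy ketone and the phosphonates used as reagents are assumed to be bought.

Step 1
Reactants: 1 dimethyl diselenide; 2 acetaldehyde
Product: 4 1,1-bis(methylselanyl)ethane, via methaneselenol 3 (not isolated)
Conditions: H3PO2 (50 % aq.), THF, 45 °C, selenol swept with N2 into 2, ZnCl2 (0.5 equiv), CH2Cl2, −20 °C → rt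
Reagents that add atoms: none
Why: Hypophosphorous acid reduces the Se–Se bond to the selenol, which condenses twice with the aldehyde under Lewis acid catalysis (selenoacetalisation, the selenium counterpart of thioacetal formation), and no stereocentre is formed.

Step 2
Reactants: 5 (S)-7a-methyl-2,3,7,7a-tetrahydro-1H-indene-1,5(6H)-dione
Product: 6 (S)-5-ethoxy-7a-methyl-2,6,7,7a-tetrahydro-1H-inden-1-one
Conditions: HC(OEt)3, EtOH, p-TsOH (cat.), rt; then Et3N
Reagents that add atoms: triethyl orthoformate, CCOC(OCC)OCC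
Why: Acid-catalysed dienol ether formation is far faster at the conjugated C8 carbonyl (through its extended enol, the double bonds moving to C8=C9 and C10=C1) than ketalisation of the neopentyl cyclopentanone carbonyl, as in the 3-enol ethers of steroidal 4-ene-3,17-diones, and C5 is untouched.

Step 3
Reactants: 4 1,1-bis(methylselanyl)ethane; 6 (S)-5-ethoxy-7a-methyl-2,6,7,7a-tetrahydro-1H-inden-1-one
Product: 10 (4aR,5R)-4a,5-dimethyl-4,4a,7,8-tetrahydronaphthalene-2,6(3H,5H)-dione, via 1-(methylselanyl)ethyllithium 7 (not isolated), via dienol ether hydroxy selenide 8 (not isolated), via enone hydroxy selenide 9 (not isolated)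
Conditions: 4, n-BuLi, THF, −78 °C; add 6, −78 °C; 1 M aq. HCl, THF, 0 °C; crude in CH2Cl2: AgBF4 on neutral Al2O3, rt; then DBU (cat.), rt
Reagents that add atoms: water, O
Why: Selenium–lithium exchange on 4 gives the weakly basic but strongly nucleophilic 7, which adds to the hindered, enolisable C3 carbonyl of 6 from the face opposite the C5 methyl (C3–C4 bond), and dilute acid then returns the enone. Silver cation binds the selenium of 9 and, as the C4–Se bond ionises, the C3–C5 bond antiperiplanar to it shifts to C4 while the hydroxyl becomes the C3 ketone (C4–C5 bond), a semipinacol 1,2-shift that is the known ring enlargement of cycloalkanone-derived β-hydroxy selenides. Ring A arises by this one-carbon enlargement of the five-membered ring and not by a cyclisation, so no exo or endo mode applies. The step needs C5 and not C2 to migrate, which the substrate secures because quaternary C5 carries the developing positive charge better, and C5 moves with retention so that the bought centre becomes C5 of the target. C4 is formed with inversion at the selenium-bearing carbon and hence as both epimers, which DBU equilibrates through the C3 enolate; reprotonation anti to the adjacent axial C5 methyl and the equatorial position favour the methyl cis to the C5 methyl, though the thermodynamic preference may be modest, and the other epimer is separated and put through the same equilibration again.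

Step 4
Reactants: 10 (4aR,5R)-4a,5-dimethyl-4,4a,7,8-tetrahydronaphthalene-2,6(3H,5H)-dione
Product: 11 3α-hydroxy-4β,5β-dimethyl-trans-decalin-8-one (10α-H)
Conditions: Li, NH3(l), THF, t-BuOH (2.5 equiv), −78 → −33 °C; then solid NH4Cl
Reagents that add atoms: none
Why: In this dissolving-metal (Birch-type) reduction the enone goes to its C8 enolate after protonation of C10 on the axial α face, which gives the trans ring fusion, while the C3 ketone is reduced through its ketyl to the thermodynamically preferred equatorial 3α-alcohol, the epimer that hydride reagents would not give because the syn-axial C5 methyl forces them onto the α face, and NH4Cl finally protonates the enolate to the C8 ketone.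

Step 5
Reactants: 11 3α-hydroxy-4β,5β-dimethyl-trans-decalin-8-one
Product: 12 3α-(triethylsilyloxy)-4β,5β-dimethyl-trans-decalin-8-one
Conditions: Et3SiCl, imidazole, DMF, 0 °C → rt
Reagents that add atoms: chlorotriethylsilane, CC[Si](Cl)(CC)CC
Why: This is a standard silylation of a secondary alcohol, and the triethylsilyl ether is chosen because it can later be removed in the presence of tert-butyldimethylsilyl ethers.

Step 6
Reactants: 12 3α-(triethylsilyloxy)-4β,5β-dimethyl-trans-decalin-8-one
Product: 15 (7(11)E)-12-(tert-butyldimethylsilyloxy)-3α-(triethylsilyloxy)eremophil-7(11)-en-8-one (4β,5β-dimethyl, 10α-H), via aldol adduct 13 (not isolated), via tertiary mesylate 14 (not isolated)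
Conditions: LiN(iPr)2, THF, −78 °C; 1-(TBSO)propan-2-one, −78 °C; AcOH, −78 °C; crude in CH2Cl2: MsCl, Et3N, DMAP (cat.), 0 °C; then DBU, rt
Reagents that add atoms: 1-[(tert-butyldimethylsilyl)oxy]propan-2-one, CC(=O)CO[Si](C)(C)C(C)(C)C
Why: In this directed aldol addition followed by E1cB dehydration, kinetic deprotonation of the trans-decalone goes to C7, away from the ring fusion as in 3-oxo-5α-steroids, the lithium enolate adds to the activated α-silyloxy ketone, and elimination of the mesylate through the enolate places the bulky silyloxymethyl group away from the enolate oxygen, which should give mainly the E alkene with the C13 methyl syn to the C8 carbonyl, any Z isomer being removed by chromatography.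

Step 7
Reactants: 15 (7(11)E)-12-(tert-butyldimethylsilyloxy)-3α-(triethylsilyloxy)eremophil-7(11)-en-8-one
Product: 17 (7(11)E)-9α,12-bis(tert-butyldimethylsilyloxy)-3α-(triethylsilyloxy)eremophil-7(11)-en-8-one, via silyl dienol ether 16 (not isolated)
Conditions: TBSOTf, Et3N, CH2Cl2, 0 °C; crude: mCPBA, NaHCO3, CH2Cl2, −20 → 0 °C
Reagents that add atoms: tert-butyldimethylsilyl trifluoromethanesulfonate, CC(C)(C)[Si](C)(C)OS(=O)(=O)C(F)(F)F; 3-chloroperoxybenzoic acid, OOC(=O)c1cccc(Cl)c1
Why: Soft enolisation of the β,β-disubstituted enone takes place at C9, the only α carbon that bears hydrogen (as with mesityl oxide), and Rubottom oxidation of the electron-rich enol ether double bond occurs from the α face, opposite the axial C5 methyl that is 1,3 to C9, so that the 1,4-silyl shift leaves the equatorial 9α-silyloxy ketone.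

Step 8
Reactants: 17 (7(11)E)-9α,12-bis(tert-butyldimethylsilyloxy)-3α-(triethylsilyloxy)eremophil-7(11)-en-8-one
Product: 18 (7(11)E)-9α,12-bis(tert-butyldimethylsilyloxy)-3α-hydroxyeremophil-7(11)-en-8-one
Conditions: PPTS (cat.), MeOH–CH2Cl2, 0 °C
Reagents that add atoms: none
Why: Acid-catalysed methanolysis (selective desilylation) cleaves the secondary triethylsilyl ether much faster than the primary and the α-keto tert-butyldimethylsilyl ethers.

Step 9
Reactants: 19 (E)-non-3-en-2-one
Product: 20 (2E,4E)-3-methyldeca-2,4-dienenitrile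
Conditions: (EtO)2P(O)CH2CN, NaH, THF, 0 °C → rt
Reagents that add atoms: diethyl cyanomethylphosphonate, CCOP(=O)(CC#N)OCC
Why: Horner–Wadsworth–Emmons olefination of the methyl ketone should favour the 2E isomer, in which the nitrile is trans to the larger alkenyl group, and the minor 2Z isomer is removed by chromatography.

Step 10
Reactants: 20 (2E,4E)-3-methyldeca-2,4-dienenitrile
Product: 21 (2E,4E)-3-methyldeca-2,4-dienal
Conditions: iBu2AlH, toluene, −78 °C; then 1 M aq. HCl, 0 °C
Reagents that add atoms: water, O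
Why: The aluminium hydride adds once to the nitrile and the resulting aluminium imine is hydrolysed to the aldehyde on work-up (partial nitrile reduction), the alkene geometry being unaffected at low temperature.

Step 11
Reactants: 21 (2E,4E)-3-methyldeca-2,4-dienal
Product: 22 ethyl (2E,4E,6E)-5-methyldodeca-2,4,6-trienoate
Conditions: (EtO)2P(O)CH2CO2Et, NaH, THF, 0 °C → rt
Reagents that add atoms: triethyl phosphonoacetate, CCOC(=O)CP(=O)(OCC)OCC
Why: Horner–Wadsworth–Emmons olefination of an aldehyde with a stabilised phosphonate anion is reliably E-selective.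

Step 12
Reactants: 22 ethyl (2E,4E,6E)-5-methyldodeca-2,4,6-trienoate
Product: 23 (2E,4E,6E)-5-methyldodeca-2,4,6-trienoic acid
Conditions: LiOH, THF–MeOH–H2O, rt; then 1 M aq. HCl to pH 3
Reagents that add atoms: lithium hydroxide, [Li+].[OH-]
Why: Saponification of the ethyl ester under mild conditions should not isomerise the all-E triene.

Step 13
Reactants: 18 (7(11)E)-9α,12-bis(tert-butyldimethylsilyloxy)-3α-hydroxyeremophil-7(11)-en-8-one; 23 (2E,4E,6E)-5-methyldodeca-2,4,6-trienoic acid
Product: 24 (7(11)E)-9α,12-bis(tert-butyldimethylsilyloxy)-8-oxoeremophil-7(11)-en-3α-yl (2E,4E,6E)-5-methyldodeca-2,4,6-trienoate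
Conditions: DCC, DMAP (cat.), CH2Cl2, 0 °C → rt
Reagents that add atoms: none
Why: Steglich esterification acylates the only free hydroxyl, and the configuration at C3 is retained because the C3–O bond is not broken.

Step 14
Reactants: 24 (7(11)E)-9α,12-bis(tert-butyldimethylsilyloxy)-8-oxoeremophil-7(11)-en-3α-yl (2E,4E,6E)-5-methyldodeca-2,4,6-trienoate
Product: 25 (7(11)E)-9α,12-dihydroxy-8-oxoeremophil-7(11)-en-3α-yl (2E,4E,6E)-5-methyldodeca-2,4,6-trienoate (CNP0226738.2)
Conditions: HF·pyridine, pyridine, THF, 0 °C → rt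
Reagents that add atoms: none
Why: Fluoride-mediated cleavage of both silyl ethers under buffered, weakly acidic conditions should leave the ester, the α-ketol and the tetrasubstituted enone untouched.

Compound list
1 | dimethyl diselenide | C[Se][Se]C | starting material
2 | acetaldehyde | CC=O | starting material
3 | methaneselenol | C[SeH] | intermediate
4 | 1,1-bis(methylselanyl)ethane | CC([Se]C)[Se]C | intermediate
5 | (S)-7a-methyl-2,3,7,7a-tetrahydro-1H-indene-1,5(6H)-dione | O=C1CCC2=CC(=O)CC[C@]12C | starting material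
6 | (S)-5-ethoxy-7a-methyl-2,6,7,7a-tetrahydro-1H-inden-1-one (dienol ethyl ether of 5) | O=C1CC=C2C=C(OCC)CC[C@]12C | intermediate
7 | 1-(methylselanyl)ethyllithium | [Li]C(C)[Se]C | intermediate
8 | 5-ethoxy-7a-methyl-1-[1-(methylselanyl)ethyl]-2,6,7,7a-tetrahydro-1H-inden-1-ol, hydroxyl cis to the angular methyl, both epimers at the selenium-bearing carbon | CCOC1=CC2=CC[C@@](O)(C(C)[Se]C)[C@@]2(C)CC1 | intermediate
9 | 1-hydroxy-7a-methyl-1-[1-(methylselanyl)ethyl]-1,2,3,6,7,7a-hexahydro-5H-inden-5-one, hydroxyl cis to the angular methyl, both epimers at the selenium-bearing carbon | O=C1C=C2CC[C@@](O)(C(C)[Se]C)[C@@]2(C)CC1 | intermediate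
10 | (4aR,5R)-4a,5-dimethyl-4,4a,7,8-tetrahydronaphthalene-2,6(3H,5H)-dione (4β,5β-dimethyl-octal-9(10)-ene-3,8-dione) | O=C1CCC2=CC(=O)CC[C@]2(C)[C@H]1C | intermediate
11 | 3α-hydroxy-4β,5β-dimethyl-trans-decalin-8-one (10α-H) | O[C@@H]1CC[C@H]2CC(=O)CC[C@]2(C)[C@H]1C | intermediate
12 | 3α-(triethylsilyloxy)-4β,5β-dimethyl-trans-decalin-8-one | CC[Si](CC)(CC)O[C@@H]1CC[C@H]2CC(=O)CC[C@]2(C)[C@H]1C | intermediate
13 | 7-[1-(tert-butyldimethylsilyloxy)-2-hydroxypropan-2-yl] derivative of 12, mixture at C7 and C11 | CC[Si](CC)(CC)O[C@@H]1CC[C@H]2CC(=O)C(C(C)(O)CO[Si](C)(C)C(C)(C)C)C[C@]2(C)[C@H]1C | intermediate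
14 | tertiary methanesulfonate of 13 | CC[Si](CC)(CC)O[C@@H]1CC[C@H]2CC(=O)C(C(C)(OS(C)(=O)=O)CO[Si](C)(C)C(C)(C)C)C[C@]2(C)[C@H]1C | intermediate
15 | (7(11)E)-12-(tert-butyldimethylsilyloxy)-3α-(triethylsilyloxy)eremophil-7(11)-en-8-one (4β,5β-dimethyl, 10α-H) | CC[Si](CC)(CC)O[C@@H]1CC[C@H]2CC(=O)/C(=C(\C)CO[Si](C)(C)C(C)(C)C)C[C@]2(C)[C@H]1C | intermediate
16 | 8-(tert-butyldimethylsilyloxy)-7(11),8-diene (silyl dienol ether of 15) | CC[Si](CC)(CC)O[C@@H]1CC[C@H]2C=C(O[Si](C)(C)C(C)(C)C)/C(=C(\C)CO[Si](C)(C)C(C)(C)C)C[C@]2(C)[C@H]1C | intermediate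
17 | (7(11)E)-9α,12-bis(tert-butyldimethylsilyloxy)-3α-(triethylsilyloxy)eremophil-7(11)-en-8-one | CC[Si](CC)(CC)O[C@@H]1CC[C@H]2[C@H](O[Si](C)(C)C(C)(C)C)C(=O)/C(=C(\C)CO[Si](C)(C)C(C)(C)C)C[C@]2(C)[C@H]1C | intermediate
18 | (7(11)E)-9α,12-bis(tert-butyldimethylsilyloxy)-3α-hydroxyeremophil-7(11)-en-8-one | O[C@@H]1CC[C@H]2[C@H](O[Si](C)(C)C(C)(C)C)C(=O)/C(=C(\C)CO[Si](C)(C)C(C)(C)C)C[C@]2(C)[C@H]1C | intermediate
19 | (E)-non-3-en-2-one | CCCCC/C=C/C(C)=O | starting material
20 | (2E,4E)-3-methyldeca-2,4-dienenitrile | CCCCC/C=C/C(C)=C/C#N | intermediate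
21 | (2E,4E)-3-methyldeca-2,4-dienal | CCCCC/C=C/C(C)=C/C=O | intermediate
22 | ethyl (2E,4E,6E)-5-methyldodeca-2,4,6-trienoate | CCCCC/C=C/C(C)=C/C=C/C(=O)OCC | intermediate
23 | (2E,4E,6E)-5-methyldodeca-2,4,6-trienoic acid | CCCCC/C=C/C(C)=C/C=C/C(=O)O | intermediate
24 | (7(11)E)-9α,12-bis(tert-butyldimethylsilyloxy)-8-oxoeremophil-7(11)-en-3α-yl (2E,4E,6E)-5-methyldodeca-2,4,6-trienoate | CCCCC/C=C/C(C)=C/C=C/C(=O)O[C@@H]1CC[C@H]2[C@H](O[Si](C)(C)C(C)(C)C)C(=O)/C(=C(\C)CO[Si](C)(C)C(C)(C)C)C[C@]2(C)[C@H]1C | intermediate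
25 | (7(11)E)-9α,12-dihydroxy-8-oxoeremophil-7(11)-en-3α-yl (2E,4E,6E)-5-methyldodeca-2,4,6-trienoate (4β,5β-dimethyl, 10α-H) | CCCCC/C=C/C(C)=C/C=C/C(=O)O[C@@H]1CC[C@H]2[C@H](O)C(=O)/C(=C(\C)CO)C[C@]2(C)[C@H]1C | target

Total step count: 14. Longest linear sequence: 9 steps (5 → 6 → 10 → 11 → 12 → 15 → 17 → 18 → 24 → 25; steps 2 to 8, 13 and 14).

Steps most likely to fail

Step 3. What may go wrong: proton abstraction from the doubly activated C2 methylene of 6 in place of carbonyl addition, shift of C2 or closure to the epoxide in place of the C5 shift, and only a weak thermodynamic bias between the C4 epimers. The fallback sets out from 5 and comes back at 10. Wittig ethylidenation of the saturated carbonyl of 5 (EtPPh3Br, KOtBu, THF) should give the Z-ethylidene enone F1. OsO4 (cat.) with N-methylmorpholine N-oxide should dihydroxylate the exocyclic alkene from the α face to the diol F2. MsCl in pyridine should sulfonylate only the secondary hydroxyl to give the hydroxy mesylate F3. Et3Al in CH2Cl2 at −78 → 0 °C then triggers the semipinacol shift of C5 onto the mesylate carbon, and DBU equilibration as in step 3 gives 10.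

Step 6. What may go wrong: proton transfer to the enolisable ketone or retro-aldol cleavage during the addition, and poor geometric selectivity in the elimination, so that the Z alkene forms in quantity. The fallback sets out from 12 and comes back at 15. The lithium enolate of 12 is added to 1,1-dimethoxypropan-2-one to give the hydroxy acetal F4, which is dehydrated through its mesylate F5 (MsCl, Et3N; then DBU) to the enone acetal F6. Mild hydrolysis (oxalic acid on wet SiO2, CH2Cl2) frees the keto aldehyde F7. F7 is an ene-1,4-dicarbonyl compound whose geometric isomers interconvert readily (I2 cat.), and the isomer with the two carbonyl groups anti should be favoured, so the geometry is set under thermodynamic control. NaBH4 at −78 °C should reduce only the aldehyde to the allylic alcohol F8, and TBSCl with imidazole returns to 15.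

Step 4. What may go wrong: further reduction of the C8 ketone if the enolate is protonated while lithium remains, pinacol coupling, or incomplete reduction at C3. The fallback sets out from 10 and comes back at 11. NaBH4 in EtOH at −20 °C should reduce only the saturated C3 ketone, from the open α face, to the axial 3β-hydroxy enone F9. A Mitsunobu reaction with 4-nitrobenzoic acid (PPh3, DIAD, toluene) inverts C3 to the equatorial 3α-(4-nitrobenzoate) F10, and K2CO3 in MeOH frees the 3α-hydroxy enone F11. Li in NH3 with t-BuOH then has only the enone to reduce, and NH4Cl gives 11.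

Further compounds
F1 | step 3 | (Z)-1-ethylidene-7a-methyl-1,2,3,6,7,7a-hexahydro-5H-inden-5-one, ethylidene methyl cis to C5 | C/C=C1/CCC2=CC(=O)CC[C@]12C
F2 | step 3 | 1-hydroxy-1-(1-hydroxyethyl)-7a-methyl-1,2,3,6,7,7a-hexahydro-5H-inden-5-one, both hydroxyls added on the α face | C[C@H](O)[C@@]1(O)CCC2=CC(=O)CC[C@]12C
F3 | step 3 | secondary methanesulfonate of F2 | C[C@H](OS(C)(=O)=O)[C@@]1(O)CCC2=CC(=O)CC[C@]12C
F4 | step 6 | 7-(2-hydroxy-1,1-dimethoxypropan-2-yl) derivative of 12, mixture at C7 and C11 | CC[Si](CC)(CC)O[C@@H]1CC[C@H]2CC(=O)C(C(C)(O)C(OC)OC)C[C@]2(C)[C@H]1C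
F5 | step 6 | tertiary methanesulfonate of F4 | CC[Si](CC)(CC)O[C@@H]1CC[C@H]2CC(=O)C(C(C)(OS(C)(=O)=O)C(OC)OC)C[C@]2(C)[C@H]1C
F6 | step 6 | (7(11)E)-12,12-dimethoxy-3α-(triethylsilyloxy)eremophil-7(11)-en-8-one | CC[Si](CC)(CC)O[C@@H]1CC[C@H]2CC(=O)/C(=C(\C)C(OC)OC)C[C@]2(C)[C@H]1C
F7 | step 6 | (7(11)E)-8-oxo-3α-(triethylsilyloxy)eremophil-7(11)-en-12-al | CC[Si](CC)(CC)O[C@@H]1CC[C@H]2CC(=O)/C(=C(\C)C=O)C[C@]2(C)[C@H]1C
F8 | step 6 | (7(11)E)-12-hydroxy-3α-(triethylsilyloxy)eremophil-7(11)-en-8-one | CC[Si](CC)(CC)O[C@@H]1CC[C@H]2CC(=O)/C(=C(\C)CO)C[C@]2(C)[C@H]1C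
F9 | step 4 | 3β-hydroxy-4β,5β-dimethyl-octal-9(10)-en-8-one | O[C@H]1CCC2=CC(=O)CC[C@]2(C)[C@H]1C
F10 | step 4 | 3α-(4-nitrobenzoyloxy)-4β,5β-dimethyl-octal-9(10)-en-8-one | O=C(O[C@@H]1CCC2=CC(=O)CC[C@]2(C)[C@H]1C)c1ccc(cc1)[N+](=O)[O-]
F11 | step 4 | 3α-hydroxy-4β,5β-dimethyl-octal-9(10)-en-8-one | O[C@@H]1CCC2=CC(=O)CC[C@]2(C)[C@H]1C
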